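## Retrosynthetic overview
1. 17 ⇒ 14: the enone is made last, by a singlet-oxygen ene reaction and dehydration of the ring alkene. The C=O lands on the old =CH and the C=C moves one position.
2. 14 ⇒ 11 ⇒ 9 ⇒ 8: the C11 carbinol and the E-C9=C10 bond come from a Sharpless epoxide (PhSe− opening, selenoxide elimination). The allylic alcohol comes from SeO2 oxidation of the prenyl end.
3. 8 ⇒ 5: the only ring is closed by the biosynthetic 1,6-closure of a farnesyl-type cation (farnesyl → nerolidyl-type isomerisation, C1–C6 bond, bisabolyl cation, loss of H from C14). It is run on a C15-oxygenated substrate under a confined chiral counter-anion, which sets C6.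
4. 5 ⇒ 3 ⇒ 1: both allylic oxygens (leaving group at C1, final ester at C15) come from 1,4-diboration/oxidation of (E)-β-farnesene followed by double acylation.
5. Ring order: one ring only, formed in step 3.

Atom labels follow farnesane numbering: chain C1–C12, C13 on C11, C14 on C7, C15 on C3. The target is (6R,11R).

The sense of induction of the new cyclisation cannot be predicted, so the enantiomer of the acid that leads to the (R)-product is assigned by a test reaction, both being equally accessible.

## Route

Step 1
Reactants: 1 (E)-β-farnesene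
Product: 3 (2Z)-2-[(3E)-4,8-dimethylnona-3,7-dien-1-yl]but-2-ene-1,4-diol, via 1,4-bis(boronate) 2 (not isolated)
Conditions: B2pin2 (1.05 equiv), Ni(cod)2 (2.5 mol %), PCy3 (2.5 mol %), toluene, 60 °C; then THF, 3 M NaOH, 30 % H2O2, 0 °C → rt
Reagents that add atoms: bis(pinacolato)diboron, CC1(C)OB(OC1(C)C)B1OC(C)(C)C(C)(C)O1 (the two boryl groups of 2 only); hydrogen peroxide, OO (the two hydroxyl oxygens of 3)
Why: Zerovalent-nickel-catalysed 1,4-diboration occurs only at the conjugated diene, which binds s-cis so that both CH2B groups end up cis on the new C2=C3 bond and the isolated trisubstituted alkenes are untouched, and stereoretentive alkaline peroxide oxidation of the C–B bonds gives the diol; no stereocentre is formed.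

Step 2
Reactants: 3 the diol; 4 isobutyric anhydride
Product: 5 (2Z)-2-[(3E)-4,8-dimethylnona-3,7-dien-1-yl]but-2-ene-1,4-diyl bis(2-methylpropanoate)
Conditions: (iPrCO)2O (2.5 equiv), Et3N, 4-(dimethylamino)pyridine (5 mol %), CH2Cl2, 0 °C → rt
Reagents that add atoms: isobutyric anhydride (4), CC(C)C(=O)OC(=O)C(C)C
Why: Nucleophile-catalysed esterification of two primary allylic alcohols, which in one operation installs the final C15 ester and turns the C1 oxygen into the leaving group for ring closure; no stereocentre is formed.

Step 3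
Reactants: 5 the bis(isobutyrate)
Product: 8 [(4R)-4-(6-methylhepta-1,5-dien-2-yl)cyclohex-1-en-1-yl]methyl 2-methylpropanoate (15-isobutyryloxy-β-bisabolene), via vinyl-dioxolanylium cation 6 (not isolated), via bisabolyl cation 7 (not isolated)
Conditions: HX* (5 mol %) = imidodiphosphorimidate acid HN[P(=NSO2CF3)(O2C20H10Ar2)]2 as the single enantiomer that gives (R)-8, where O2C20H10Ar2 = 3,3'-Ar2-1,1'-binaphthalene-2,2'-diolate and Ar = 3,5-(CF3)2C6H3; CH2Cl2/(CF3)3COH 9:1, −30 °C
Reagents that add atoms: none
Why: Proposed new method: the strong confined acid ionises the C1 ester (the only one that gives a tertiary-stabilised allyl cation), the neighbouring C15 ester carbonyl captures C3 to give cation 6, in which C3 is sp3 so the vinyl group can turn into the cisoid rotamer (the laboratory copy of the farnesyl → nerolidyl diphosphate isomerisation, which makes the unsuitable C2=C3 geometry of 5 irrelevant and lets both enantiomers of 6 interconvert through the open cation), the C6=C7 bond then attacks C1 in a chair-like anti SN2′ 1,6-closure inside the chiral anion pocket, which sets C6 as R, and the anion removes the most accessible proton of cation 7, one of the C14 methyl group, to give the 1,1-disubstituted alkene and return the acid; the closest known reaction types are the chiral-leaving-group/organoaluminium cyclisation of neryl and farnesyl ethers to limonene and bisabolenes, the confined-acid carbonyl-ene cyclisation of neral to isopiperitenol, the imidodiphosphorimidate-catalysed polyene cyclisation of homofarnesol, and acyloxonium neighbouring-group participation.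

Step 4
Reactants: 8 the cyclised ester
Product: 9 {(4R)-4-[(5E)-7-hydroxy-6-methylhepta-1,5-dien-2-yl]cyclohex-1-en-1-yl}methyl 2-methylpropanoate
Conditions: SeO2 (0.3 equiv), tBuOOH (2.5 equiv), salicylic acid (0.1 equiv), CH2Cl2, 0 °C → rt
Reagents that add atoms: tert-butyl hydroperoxide, CC(C)(C)OO (terminal oxygen source); selenium dioxide, O=[Se]=O (passes the oxygen on)
Why: Catalytic SeO2/tBuOOH allylic hydroxylation (ene reaction, then 2,3-sigmatropic shift) picks the most electron-rich alkene, the prenyl end (the ring alkene is deactivated by its allylic ester and the 1,1-disubstituted alkene reacts more slowly), and oxidises the methyl group trans to the chain, giving the E-allylic alcohol with C6 untouched.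

Step 5
Reactants: 9 the allylic alcohol; 4 isobutyric anhydride
Product: 11 {(2S,3S)-2-methyl-3-[3-((1R)-4-{[(2-methylpropanoyl)oxy]methyl}cyclohex-3-en-1-yl)but-3-en-1-yl]oxiran-2-yl}methyl 2-methylpropanoate, via epoxy alcohol 10 (not isolated)
Conditions: Ti(OiPr)4 (10 mol %), L-(+)-diethyl tartrate (12 mol %), tBuOOH (1.5 equiv), 4 Å sieves, CH2Cl2, −20 °C; then P(OMe)3 (0.6 equiv); then Et3N, 4-(dimethylamino)pyridine, (iPrCO)2O, −20 → 0 °C
Reagents that add atoms: tert-butyl hydroperoxide, CC(C)(C)OO (epoxide oxygen); isobutyric anhydride (4), CC(C)C(=O)OC(=O)C(C)C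
Why: Katsuki–Sharpless asymmetric epoxidation touches only the alkene bearing the free allylic hydroxyl, L-(+)-tartrate delivers oxygen to the face that gives the (10S,11S)-epoxide (reagent control, fixing the C11–O bond of the target, with no influence from the remote C6), and the crude epoxy alcohol is esterified in the same flask once the excess hydroperoxide has been reduced (in situ derivatisation).

Step 6
Reactants: 11 the epoxy ester
Product: 14 {(4R)-4-[(4E,6R)-6-hydroxy-6-methyl-7-(2-methylpropanoyloxy)hepta-1,4-dien-2-yl]cyclohex-1-en-1-yl}methyl 2-methylpropanoate, via hydroxy selenide 12 (not isolated), via selenoxide 13 (not isolated)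
Conditions: (PhSe)2 (0.6 equiv), NaBH4 (1.3 equiv), EtOH, rt → 60 °C; then THF, pyridine, 30 % H2O2, 0 °C → rt
Reagents that add atoms: diphenyl diselenide, c1ccc(cc1)[Se][Se]c1ccccc1 (PhSe group of 12 and 13 only, nothing of it stays in 14); hydrogen peroxide, OO (Se=O oxygen of 13 only)
Why: Sharpless–Lauer epoxide-to-allylic-alcohol transposition, in which the soft borate-bound PhSe− (too mild to cleave the esters) opens the epoxide by SN2 attack at the less hindered C10 so that the C11–O bond and its configuration are kept (the descriptor changes from S to R only because the CIP ranks change), and the selenoxide undergoes syn elimination, which can only go towards C9 because C11 carries no hydrogen, to give the E-alkene.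

Step 7
Reactants: 14 the tertiary allylic alcohol
Product: 17 CNP0536801.1 {(4R)-4-[(4E,6R)-6-hydroxy-6-methyl-7-(2-methylpropanoyloxy)hepta-1,4-dien-2-yl]-6-oxocyclohex-1-en-1-yl}methyl 2-methylpropanoate, via allylic hydroperoxide 15 (not isolated), via peroxyacetate 16 (not isolated)
Conditions: O2, 5,10,15,20-tetraphenylporphyrin (0.5 mol %), white LED, CH2Cl2, −20 °C; then Ac2O, iPr2NEt, 0 °C → rt
Reagents that add atoms: dioxygen, O=O (both oxygens of 15 and 16, one stays as the ketone oxygen of 17); acetic anhydride, CC(=O)OC(C)=O (acetyl group of 16 only)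
Why: Schenck ene reaction followed by Kornblum–DeLaMare-type dehydration, in which singlet oxygen reacts much faster with the one trisubstituted alkene than with the 1,1- and 1,2-disubstituted ones, bonds to the less substituted C2 and takes an axial ring hydrogen at C4 geminal to the bulky, electron-poor CH2OCOiPr group (whose own hydrogens are deactivated) so that the C=C moves to C3=C4, and acetylation of the OOH group with base-induced loss of acetic acid converts both C2 epimers into one ketone, while the non-nucleophilic base spares the new allylic ester, the tertiary alcohol, C6 and C11.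

## Compound list
1 | (E)-β-farnesene, (6E)-7,11-dimethyl-3-methylidenedodeca-1,6,10-triene | C=CC(=C)CC/C=C(\C)CCC=C(C)C | starting material
2 | 1,4-bis(pinacolboryl) adduct of 1, both CH2B groups cis on C2=C3 | CC1(C)OB(C/C=C(\CB2OC(C)(C)C(C)(C)O2)CC/C=C(\C)CCC=C(C)C)OC1(C)C | intermediate
3 | (2Z)-2-[(3E)-4,8-dimethylnona-3,7-dien-1-yl]but-2-ene-1,4-diol | OC/C=C(\CO)CC/C=C(\C)CCC=C(C)C | intermediate
4 | isobutyric anhydride | CC(C)C(=O)OC(=O)C(C)C | starting material
5 | bis(isobutyrate) of 3 | CC(C)C(=O)OC/C=C(\COC(=O)C(C)C)CC/C=C(\C)CCC=C(C)C | intermediate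
6 | 4-[(3E)-4,8-dimethylnona-3,7-dienyl]-2-isopropyl-4-vinyl-1,3-dioxolan-2-ylium ion (C3 epimers interconvert) | CC(C)C1=[O+]C(C=C)(CC/C=C(\C)CCC=C(C)C)CO1 | intermediate
7 | (6R)-15-isobutyryloxybisabolyl cation (charge at C7) | C[C+](CCC=C(C)C)[C@H]1CC=C(COC(=O)C(C)C)CC1 | intermediate
8 | [(4R)-4-(6-methylhepta-1,5-dien-2-yl)cyclohex-1-en-1-yl]methyl isobutyrate | C=C(CCC=C(C)C)[C@H]1CC=C(COC(=O)C(C)C)CC1 | intermediate
9 | (6R,10E)-12-hydroxy derivative of 8 | C=C(CC/C=C(\C)CO)[C@H]1CC=C(COC(=O)C(C)C)CC1 | intermediate
10 | (6R,10S,11S)-10,11-epoxy-12-ol | C=C(CC[C@@H]1O[C@@]1(C)CO)[C@H]1CC=C(COC(=O)C(C)C)CC1 | intermediate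
11 | (6R,10S,11S)-10,11-epoxy-12,15-bis(isobutyrate) | C=C(CC[C@@H]1O[C@@]1(C)COC(=O)C(C)C)[C@H]1CC=C(COC(=O)C(C)C)CC1 | intermediate
12 | (6R,10R,11S)-11-hydroxy-10-(phenylselanyl) diester | C=C(CC[C@@H]([Se]c1ccccc1)[C@@](C)(O)COC(=O)C(C)C)[C@H]1CC=C(COC(=O)C(C)C)CC1 | intermediate
13 | selenoxide of 12 (mixture at Se) | C=C(CC[C@@H]([Se](=O)c1ccccc1)[C@@](C)(O)COC(=O)C(C)C)[C@H]1CC=C(COC(=O)C(C)C)CC1 | intermediate
14 | (6R,9E,11R)-11-hydroxy-12,15-bis(isobutyryloxy)bisabola-2,7(14),9-triene | C=C(C/C=C/[C@@](C)(O)COC(=O)C(C)C)[C@H]1CC=C(COC(=O)C(C)C)CC1 | intermediate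
15 | C2 allylic hydroperoxide with C3=C4 alkene (both C2 epimers) | C=C(C/C=C/[C@@](C)(O)COC(=O)C(C)C)[C@@H]1CC=C(COC(=O)C(C)C)C(OO)C1 | intermediate
16 | peroxyacetate of 15 (both C2 epimers) | C=C(C/C=C/[C@@](C)(O)COC(=O)C(C)C)[C@@H]1CC=C(COC(=O)C(C)C)C(OOC(C)=O)C1 | intermediate
17 | CNP0536801.1 | C=C(C/C=C/[C@@](C)(O)COC(=O)C(C)C)[C@@H]1CC=C(COC(=O)C(C)C)C(=O)C1 | target

## Step count and risks
Total step count: 7. Longest linear sequence: 7 (fully linear from 1).

**Step 3 (most likely to fail).** Possible failures are low enantioselectivity, proton loss from C8 or C6 instead of C14, acyclic trienes by simple elimination, or protonation of the prenyl alkene. The fallback sets out from 5 and returns at 8. It gives up catalyst control and uses a racemic closure followed by resolution. Compound 5 is treated with the stoichiometric bulky Lewis acid MeAl(OC6H2-2,6-tBu2-4-Me)2 in CH2Cl2 at −78 → −20 °C. This reagent class is known for turning neryl and farnesyl phosphates into limonene and bisabolenes, and its aluminate acts as a hindered, irreversible proton sink, so no free acid builds up. This gives racemic cyclised ester F1. Preparative supercritical-fluid chromatography on an amylose tris(3,5-dimethylphenylcarbamate) phase then separates 8 from the (S)-enantiomer F2, which is discarded.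

**Step 7.** Possible failures are formation of the tertiary C3 hydroperoxide, attack of singlet oxygen on the 1,1-disubstituted alkene, or loss of the sensitive allylic ester. The fallback sets out from 14 and returns at 17. It replaces the pericyclic oxidation with polar nitrosation, the logic of the limonene-to-carvone process. NOCl (from isoamyl nitrite and Me3SiCl, CH2Cl2, −20 °C) adds in the Markovnikov sense to the one trisubstituted alkene to give nitroso chloride F3. NaOAc in warm DMF removes HCl and gives conjugated oxime F4. Oxime exchange with aqueous acetone and pyridinium p-toluenesulfonate at 50 °C releases 17.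

**Step 4.** Possible failures are modest yield, over-oxidation to the enal, or attack next to the 1,1-disubstituted alkene. The fallback sets out from 8 and returns at 9. It replaces C–H oxidation with cleavage and re-olefination. One equivalent of mCPBA (NaHCO3, CH2Cl2, −20 °C) epoxidises the most electron-rich alkene to give terminal epoxide F5. H5IO6 in aqueous THF cleaves it to aldehyde F6. Wittig reaction with Ph3P=C(CH3)CHO in toluene at 90 °C gives (E)-enal F7. Luche reduction (NaBH4, CeCl3·7H2O, MeOH, 0 °C) then gives 9.

## Further compounds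
F1 | step 3 | racemic [4-(6-methylhepta-1,5-dien-2-yl)cyclohex-1-en-1-yl]methyl isobutyrate | C=C(CCC=C(C)C)C1CC=C(COC(=O)C(C)C)CC1
F2 | step 3 | [(4S)-4-(6-methylhepta-1,5-dien-2-yl)cyclohex-1-en-1-yl]methyl isobutyrate | C=C(CCC=C(C)C)[C@@H]1CC=C(COC(=O)C(C)C)CC1
F3 | step 7 | 3-chloro-2-nitroso adduct of 14 (isolated as its dimer, mixture at C2 and C3) | C=C(C/C=C/[C@@](C)(O)COC(=O)C(C)C)[C@@H]1CCC(Cl)(COC(=O)C(C)C)C(N=O)C1
F4 | step 7 | oxime of 17 | C=C(C/C=C/[C@@](C)(O)COC(=O)C(C)C)[C@@H]1CC=C(COC(=O)C(C)C)C(=NO)C1
F5 | step 4 | 10,11-epoxide of 8 (both C10 epimers) | CC1(C)OC1CCC(=C)[C@H]1CC=C(COC(=O)C(C)C)CC1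
F6 | step 4 | {(4R)-4-(5-oxopent-1-en-2-yl)cyclohex-1-en-1-yl}methyl isobutyrate | O=CCCC(=C)[C@H]1CC=C(COC(=O)C(C)C)CC1
F7 | step 4 | {(4R)-4-[(5E)-6-methyl-7-oxohepta-1,5-dien-2-yl]cyclohex-1-en-1-yl}methyl isobutyrate | O=C/C(C)=C/CCC(=C)[C@H]1CC=C(COC(=O)C(C)C)CC1
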